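## The problem

Amaurone B (36) links a fully substituted cyclohexane through an all-E triene to a 2-methoxy-3,5-dimethyl-4-pyranone. The ring is numbered C1 (CH bearing the chain), C2 (CHMe), C3 (CMeOH), C4 (CHOAc), C5 (CMeOH), C6 (CHOAc), and the chain C7 to C12 from ring to heterocycle. All six ring atoms are stereocentres (C1 R, C2 S, C3 R, C4 R, C5 S, C6 S) and two are tertiary carbinols. No second ring is fused to the carbocycle, so relative configuration must be passed on around one monocycle. The pattern is simple: the chain at C1 and the methyl groups at C2, C3 and C5 lie on one face (α below) and all four oxygens lie on the other (β). A cis C1/C2 pair set first can therefore shield α and send every later oxidant to β. The oxygens differ only as secondary (acetylated) and tertiary (free). This is easy to exploit at the end but not earlier, because acetates do not survive enolate chemistry and an O6 acetate is β to C7 and would be eliminated once C7 is a carbonyl carbon. The triene–pyranone is sensitive to light, to alkene-seeking oxidants and, as a vinylogous carbonate, to strong acid and nucleophiles, so it must arrive after the ring oxidations, with E control at the trisubstituted alkenes C7=C8 and C11=C12. The key step is possible because the C1–C2 bond joins two cis CH centres while C3–C6, stripped of oxygen, form a 1,3-dimethyl-1,3-diene. The ring is thus an oxidised cis-5,6-disubstituted cyclohexa-1,3-diene, the product of disrotatory closure of an E,Z,E triene; that closure carries no absolute information, so the enantiomer must be selected separately.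

## Retrosynthesis

**Acetates and ketals.** The acyl–oxygen bonds at O4 and O6 of 36 are cut first, giving tetrol 35, which is masked as bis-acetonide 34. Acetylating earlier, at tetrol 16, would expose the esters to ylides and to a lithium dienolate and would place a leaving group β to the C7 aldehyde. Pairing O3/O4 and O5/O6 in two dioxolanes caps all four hydroxyls with one reagent. The forward steps need only a hydrolysis the pyranone tolerates and a distinction between secondary and tertiary hydroxyl.

**C11=C12.** This cut splits 34 into dienal 23 and 2-ethylpyranone 30. Cutting at C9=C10 or C10–C11 instead would need a pyranone carrying a phosphonate, stannane or boronate side arm, which is a much longer fragment. In contrast 30 takes three steps, and its ethyl group becomes the nucleophile on vinylogous deprotonation (31). The cut removes the heterocycle and one trisubstituted alkene. The forward direction requires 1,2-addition (32) and an elimination through mesylate 33 that gives the E alkene.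

**C9=C10 and C7=C8.** Two Wittig cuts lead from 23 through enal 21 to aldehyde 19, using the commercial formyl ylides 22 and 20. Ester ylides would cost a reduction and an oxidation per alkene. After these cuts only the ring with the one-carbon handle C7 remains. The forward reactions must be E-selective and near neutral, so that C1 is not epimerised and O6 is not expelled.

**Oxidation level and protection at C7.** Aldehyde 19 comes from alcohol 18, 18 from acetate 17, and 17 from tetrol 16. No skeletal bond is cut. The O7 acetate is the group the resolution installs, so it costs no separate protection step.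

**C4–O and C5–O.** These two cis oxygens are removed together as a suprafacial dihydroxylation, 16 from cyclohexenediol 14 through osmate 15. Removing any other vicinal pair would not leave an alkene flanked by two allylic hydroxyls. Two stereocentres disappear. The forward reaction must attack the β face, syn to both hydroxyls, which calls for a hydrogen-bond-directed osmium reagent rather than an undirected one.

**C3–O and C6–O.** A cis-1,4-diol across an alkene is the retron of dioxygen [4+2] addition and O–O reduction, so 14 comes from endoperoxide 13 and 13 from diene 12. The tertiary carbinol C3 arises without any carbonyl addition, whereas epoxide-based sequences would give trans relationships. Two more stereocentres disappear and 12 keeps only C1 and C2. The forward reaction needs β-face attack and cycloaddition in preference to the ene reaction.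

**Absolute configuration.** Acetate 12 is traced to racemic alcohol 11 by an enzymatic acylation. Selecting the enantiomer here, on a cheap early compound, wastes the least material. The forward step asks a lipase to read a stereocentre adjacent to the carbinol carbon.

**C1–C2, the key cut.** Opening this bond of 11 with reorganisation of the diene gives acyclic, achiral trienol 10. No other ring bond joins two cis CH centres next to a diene, so only this cut turns a ring and two stereocentres into alkene geometry alone. The forward closure must be disrotatory and must outrun hydrogen shifts and geometric isomerisation.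

**C3–C4 of the triene.** Cutting 10 at the single bond between the central and one terminal alkene gives iodide 7 and boronate 9. Each alkene then has its own stereodefined origin. Boronate 9 comes from but-2-yne (8) by syn hydroboration. Iodide 7 comes from ester 6, which comes from alcohol 3 and ylide 4 through aldehyde 5, and 3 comes from prop-2-yn-1-ol (1) through chelate 2. The coupling must retain geometry at both partners.

**The pyranone.** Compound 30 arises by O-methylation of hydroxypyranone 28 through pyrylium salt 29. Pyranone 28 forms by lactonisation of diketo ester 27, and 27 by acylation of dianion 26 of keto ester 24 with amide 25. The methylation must occur on the lactone carbonyl oxygen.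

## Roads not taken

**Alternative 1:** The cut is C3–C4. A triazolylidene carbene would add to the C4 aldehyde of keto aldehyde A2. The resulting acyl anion equivalent would attack the C3 methyl ketone and close the ring as α-ketol A1, with the C3 carbinol in place.
- Merits: only the non-enolisable aldehyde can be inverted in polarity. Six-membered aldehyde–ketone benzoin closures are known. A2 could be made enantiopure, so nothing is lost in a resolution and no stoichiometric osmium is needed; in these respects this road is better.
- Weak points: the aldehyde sits on the fully substituted, oxygenated C5, the worst steric case for carbene addition. The amine base that frees the carbene can epimerise C2, and the C2 enolate can add to the aldehyde to close a five-membered ring. The C3 configuration would rest on a substrate bias that cannot be foreseen. The C4 ketone must still be reduced from the α face between two quaternary carbons.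
- Comparison: the key step of this alternative makes one bond and one centre, while A2 already carries four centres that need acyclic stereocontrol. The chosen plan sets against its resolution an achiral precursor of five steps and the installation of four centres in two operations.

**Alternative 2:** The cut is C1–C6. Proline would condense with the only enolisable aldehyde (C7) of dialdehyde A4. The enamine carbon C1 would then add to the C6 aldehyde in a 6-enolexo aldol to give A3, with trans C1 formyl and C6 hydroxyl groups.
- Merits: the roles of the two aldehydes are unambiguous and the trans outcome fits the usual preference of such closures. A3 holds all six centres and has C7 at the oxidation level needed for the first olefination. That is better than the chosen plan, which needs a deprotection and an oxidation to reach 19, and no resolution is required.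
- Weak points: the acceptor aldehyde is attached to quaternary C5. The cis C1/C2 relationship depends on catalyst control agreeing with the bias of the adjacent C2 centre. A3 can dehydrate or revert by retro-aldol reaction. Most seriously, C2 to C5, including both tertiary carbinols, would have to be built in an open chain, which only moves the hard part of the molecule elsewhere.
- Comparison: the chosen plan draws these centres from face-selective additions to a rigid ring.

**Alternative 3:** The cuts are C2–C3 and C5–C6. Meso dioxanone A6, as its silyl enol ether A7, would add through C3 to C2 of enal A8. The second enolate at C5 would then close onto the C6 aldehyde, giving acetonide-bridged ketol A5.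
- Merits: two skeletal bonds and up to five centres form in one operation from very small pieces. The bridge protects exactly the two tertiary oxygens that stay free in 36. If it worked, this would be the shortest road, clearly shorter than the chosen one.
- Weak points: a fully substituted enol carbon must add to a β-substituted, α-branched enal, a poor acceptor prone to 1,2-attack. C1 is set by an uncontrolled protonation. Absolute configuration needs a desymmetrising catalyst for a reaction that is already hard. The C4 ketone must be reduced from the face carrying the axial C2 methyl group.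
- Comparison: the chosen plan is longer, but each of its stereocentres follows from orbital symmetry or from a predictable facial bias.

Key step: step 6

Assumption: the lipase of step 7 acylates the (1S,6S) enantiomer of 11 faster, as the empirical size rule for primary alcohols predicts when the sp3 branch C2 counts as large and the flat sp2 branch C6 as medium; if the sense is the opposite, the unreacted alcohol is the wanted one and is acetylated chemically to the same 12.

## Route

Step 1
Reactants: 1 prop-2-yn-1-ol
Product: 3 (Z)-3-iodo-2-methylprop-2-en-1-ol, via cyclic alkenylmagnesium alkoxide 2 (not isolated)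
Conditions: MeMgBr (3 equiv), CuI (10 mol %), THF, −10 °C to rt; then I2, 0 °C; aq NH4Cl
Reagents that add atoms: methylmagnesium bromide, C[Mg]Br; iodine, [I][I]
Why: Copper-catalysed carbomagnesiation of a propargylic magnesium alkoxide is a known anti addition: methyl goes to the internal carbon and magnesium ends on the terminal carbon cis to the CH2O arm, held in chelate 2. Iodinolysis with retention gives the Z iodide, which fixes the geometry of the later central alkene C4=C5.

Step 2
Reactants: 3 (Z)-3-iodo-2-methylprop-2-en-1-ol; 4 ethyl (triphenylphosphoranylidene)acetate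
Product: 6 ethyl (2E,4Z)-5-iodo-4-methylpenta-2,4-dienoate, via (Z)-3-iodo-2-methylprop-2-enal 5 (not isolated)
Conditions: activated MnO2 (excess), 4 (1.2 equiv), CH2Cl2, rt, dark
Reagents that add atoms: none
Why: One-pot MnO2 oxidation and Wittig olefination of allylic alcohols is established for β-haloenals, which are trapped as they form, so 5 has no time to isomerise. The stabilised ylide gives the E enoate, the later C1=C6 alkene.

Step 3
Reactants: 6 ethyl (2E,4Z)-5-iodo-4-methylpenta-2,4-dienoate
Product: 7 (2E,4Z)-5-iodo-4-methylpenta-2,4-dien-1-ol
Conditions: i-Bu2AlH (2.2 equiv), CH2Cl2, −78 °C; aq potassium sodium tartrate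
Reagents that add atoms: none
Why: Standard 1,2-reduction of an enoate with i-Bu2AlH; the alkenyl iodide and both alkene geometries are inert at low temperature.

Step 4
Reactants: 8 but-2-yne
Product: 9 2-[(Z)-but-2-en-2-yl]-4,4,5,5-tetramethyl-1,3,2-dioxaborolane (H and B cis)
Conditions: pinacolborane, Cp2ZrHCl (5 mol %), Et3N (10 mol %), neat, sealed tube, 60 °C
Reagents that add atoms: pinacolborane, CC1(C)OBOC1(C)C
Why: Zirconium-catalysed hydroboration of alkynes with pinacolborane is a syn addition, and the symmetrical alkyne poses no regiochemical question. H and B end cis, so after coupling the terminal methyl lies trans to C4, the E terminus the closure needs.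

Step 5
Reactants: 7 (2E,4Z)-5-iodo-4-methylpenta-2,4-dien-1-ol; 9 2-[(Z)-but-2-en-2-yl]-4,4,5,5-tetramethyl-1,3,2-dioxaborolane
Product: 10 (2E,4Z,6E)-4,6-dimethylocta-2,4,6-trien-1-ol
Conditions: Pd(PPh3)4 (5 mol %), 2 M aq KOH, THF, degassed, rt to 45 °C, dark
Reagents that add atoms: none
Why: Suzuki–Miyaura coupling of an alkenyl iodide with an alkenylboronate proceeds with retention at both partners, so the E,Z,E array is assembled from three alkenes of independently fixed geometry. The alcohol is left free because a dienyl acetate could ionise on zerovalent palladium or be saponified by the base.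

Step 6
Reactants: 10 (2E,4Z,6E)-4,6-dimethylocta-2,4,6-trien-1-ol
Product: 11 rac-[(1S,6S)-3,5,6-trimethylcyclohexa-2,4-dien-1-yl]methanol (CH2OH and the neighbouring methyl cis)
Conditions: degassed toluene (dilute), BHT (cat.), base-washed sealed tube, argon, 135 °C, dark
Reagents that add atoms: none
Why: Heating populates the helical s-cis,s-cis conformer of 10, in which the termini C1 and C2 overlap suprafacially and the six π electrons reorganise in one concerted, thermally allowed disrotatory step that forms the C1–C2 σ bond and moves the remaining π bonds to C3=C4 and C5=C6. The closest known case is the closure of (2E,4Z,6E)-octa-2,4,6-triene to cis-5,6-dimethylcyclohexa-1,3-diene at comparable temperature. The one ring formed, the six-membered carbocycle, closes by electrocyclisation, in which both termini belong to the same π system, so no exo or endo mode applies. C1 and C2 are the new stereocentres: CH2OH and CH3 are both outward (E) substituents, so disrotation turns them onto the same face and orbital symmetry together with alkene geometry fixes the cis relationship, while the two equivalent senses of disrotation give the racemate. The step needs periselectivity over sigmatropic hydrogen shifts and geometric integrity of all three alkenes. With both termini E no C–H bond points into the helix, so an antarafacial [1,7] shift has no donor, and no methyl or methylene group stands cis to a dienyl unit as a [1,5] shift would require. The C5 methyl on the central alkene disfavours the s-trans rotamer about C5–C6, the C3 methyl makes both rotamers about C3–C4 similarly crowded, and the [1,5] hydrogen shift of the product diene has a clearly higher barrier than the closure. Oxygen, acid traces and light are excluded because they would isomerise 10 or aromatise 11.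

Step 7
Reactants: 11 rac-[(1S,6S)-3,5,6-trimethylcyclohexa-2,4-dien-1-yl]methanol
Product: 12 [(1S,6S)-3,5,6-trimethylcyclohexa-2,4-dien-1-yl]methyl acetate (single enantiomer)
Conditions: Burkholderia cepacia lipase (immobilised), vinyl acetate, t-BuOMe, 0–20 °C, argon, stopped short of half conversion
Reagents that add atoms: vinyl acetate, C=COC(C)=O
Why: Lipase-catalysed irreversible transesterification is a standard kinetic resolution of primary alcohols that carry the stereocentre next to the carbinol carbon. No stereocentre is made: the enzyme picks the (1S,6S) enantiomer, and the acetate it installs then protects O7 up to step 11.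

Step 8
Reactants: 12 [(1S,6S)-3,5,6-trimethylcyclohexa-2,4-dien-1-yl]methyl acetate
Product: 14 (2,5-dihydroxy-3,5,6-trimethylcyclohex-3-en-1-yl)methyl acetate with C3-OH and C6-OH both β, via endoperoxide 13 (not isolated)
Conditions: O2, tetraphenylporphyrin (cat.), visible light, CH2Cl2, −30 °C; then thiourea, MeOH, −30 °C to rt
Reagents that add atoms: dioxygen, O=O
Why: Singlet-oxygen [4+2] cycloaddition to cyclohexa-1,3-dienes, as in the formation of ascaridole from α-terpinene, outruns the ene reaction on ring-locked s-cis dienes. Oxygen adds to the β face because one of the cis C1/C2 groups is pseudoaxial on α, which sets C3 and C6. Thiourea cleaves only the O–O bond, so both C–O bonds keep their configuration.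

Step 9
Reactants: 14 (2,5-dihydroxy-3,5,6-trimethylcyclohex-3-en-1-yl)methyl acetate
Product: 16 (2,3,4,5-tetrahydroxy-3,5,6-trimethylcyclohexyl)methyl acetate with all four hydroxyls β, via osmate ester TMEDA chelate 15 (not isolated)
Conditions: OsO4 (1.05 equiv), TMEDA (1.1 equiv), CH2Cl2, −78 °C; then sat. aq NaHSO3, THF, 60 °C
Reagents that add atoms: osmium tetroxide, O=[Os](=O)(=O)=O; N,N,N',N'-tetramethylethane-1,2-diamine, CN(C)CCN(C)C (held in 15 only)
Why: Hydrogen-bond-directed dihydroxylation of cyclic allylic alcohols with the OsO4–TMEDA complex is known to give the syn product. Both allylic hydroxyls (C3, C6) lie on β and the α face carries the C3 methyl and a pseudoaxial C1/C2 group, so direction and sterics agree and the suprafacial addition sets C4 and C5. NaHSO3 releases the diol from the hexavalent osmium ester at a pH the acetate tolerates.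

Step 10
Reactants: 16 (2,3,4,5-tetrahydroxy-3,5,6-trimethylcyclohexyl)methyl acetate
Product: 17 3,4:5,6-bis-O-isopropylidene derivative of 16 (two cis-fused dioxolanes on the β face)
Conditions: Me2C(OMe)2, camphorsulfonic acid (cat.), acetone, 4 Å sieves, rt to 40 °C
Reagents that add atoms: 2,2-dimethoxypropane, COC(C)(C)OC
Why: Acid-catalysed transketalisation; acetone ketals prefer five-membered rings on cis-1,2-diols, and only the 3,4:5,6 pairing caps all four hydroxyls, so excess reagent and removal of methanol drive the equilibrium to 17. All-cis 1,2:3,4-diacetonides are known in the inositol series.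

Step 11
Reactants: 17 bis-acetonide acetate
Product: 18 bis-acetonide primary alcohol (C7-OH)
Conditions: K2CO3 (cat.), MeOH, 0 °C to rt
Reagents that add atoms: none
Why: Base-catalysed methanolysis of a primary acetate; the ketals are inert to base.

Step 12
Reactants: 18 bis-acetonide primary alcohol
Product: 19 bis-acetonide aldehyde (C7 formyl on C1, α)
Conditions: Dess–Martin periodinane, pyridine, CH2Cl2, 0 °C to rt
Reagents that add atoms: none
Why: Dess–Martin oxidation runs under buffered, non-basic conditions, so C1 next to the new aldehyde is not epimerised. The ketal oxygen at C6 is a poor leaving group and is not eliminated.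

Step 13
Reactants: 19 bis-acetonide aldehyde; 20 2-(triphenylphosphoranylidene)propanal
Product: 21 (E)-2-methyl-3-(ring C1)prop-2-enal, bis-acetonide
Conditions: toluene, 90 °C
Reagents that add atoms: none
Why: Wittig olefination with the stabilised α-methyl formyl ylide gives E-2-methylenals in a near-neutral medium, which protects C1. The product, an α-branched enal, reacts far more slowly with 20 than 19 does, so the homologation stops after one unit.

Step 14
Reactants: 21 enal; 22 (triphenylphosphoranylidene)acetaldehyde
Product: 23 (2E,4E)-4-methyl-5-(ring C1)penta-2,4-dienal, bis-acetonide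
Conditions: toluene, 70 °C, 22 (1.1 equiv) added in portions
Reagents that add atoms: none
Why: Wittig olefination with the formylmethylene ylide is a known two-carbon homologation of enals to E-dienals. Slow addition of a small excess limits a second addition to the product.

Step 15
Reactants: 24 methyl 2-methyl-3-oxopentanoate; 25 N-methoxy-N-methylpropanamide
Product: 27 methyl 2,4-dimethyl-3,5-dioxoheptanoate (mixture of diastereomers and enol forms), via dilithium dianion 26 (not isolated)
Conditions: LiN(i-Pr)2 (2.2 equiv), THF, −78 to 0 °C; then 25, −78 to 0 °C; aq HCl
Reagents that add atoms: LiN(i-Pr)2, [Li+].CC(C)[N-]C(C)C (its lithium is carried by 26 only)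
Why: γ-Acylation of a β-keto ester dianion: the more basic terminal carbanion attacks. The N-methoxy-N-methylamide holds the adduct as a chelated tetrahedral intermediate until the quench, which prevents proton transfer from the acidic product to unreacted dianion.

Step 16
Reactants: 27 methyl 2,4-dimethyl-3,5-dioxoheptanoate
Product: 28 6-ethyl-4-hydroxy-3,5-dimethyl-2H-pyran-2-one
Conditions: DBU, toluene, reflux; aq HCl
Reagents that add atoms: none
Why: Base-induced lactonisation of a 3,5-diketo ester: the C5 enolate oxygen displaces methoxide from the ester, and the product is stabilised as the 4-hydroxy-2-pyranone. Both stereocentres of 27 vanish.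

Step 17
Reactants: 28 6-ethyl-4-hydroxy-3,5-dimethyl-2H-pyran-2-one
Product: 30 2-ethyl-6-methoxy-3,5-dimethyl-4H-pyran-4-one, via pyrylium triflate 29 (not isolated)
Conditions: MeOTf (1.2 equiv), CH2Cl2, rt; then aq NaHCO3
Reagents that add atoms: methyl trifluoromethanesulfonate, COS(=O)(=O)C(F)(F)F
Why: A hard methylating agent attacks the most basic oxygen of a neutral 4-hydroxy-2-pyranone, the lactone carbonyl, to give 29. Loss of the 4-OH proton then gives the 2-methoxy-4-pyranone rather than the 4-methoxy-2-pyranone obtained by alkylating the anion.

Step 18
Reactants: 30 2-ethyl-6-methoxy-3,5-dimethyl-4H-pyran-4-one; 23 dienal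
Product: 32 aldol adduct pyranone-CH(CH3)-CH(OH)-CH=CH-C(CH3)=CH-ring (mixture at C11 and C12), via lithium dienolate 31 (not isolated)
Conditions: LiN(SiMe3)2, THF, −78 °C; then 23, −78 °C; aq NH4Cl
Reagents that add atoms: LiN(SiMe3)2, [Li+].C[Si](C)(C)[N-][Si](C)(C)C (its lithium is carried by 31 only)
Why: Vinylogous deprotonation of 2-alkyl-4-pyranones at the side-chain CH2 and aldol addition to aldehydes is a known way to extend such pyranones, and the lithium species adds 1,2 at low temperature. The two new centres form without control and are erased in step 19.

Step 19
Reactants: 32 aldol adduct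
Product: 34 all-E triene pyranone, bis-acetonide, via allylic mesylate 33 (not isolated)
Conditions: MsCl, Et3N, CH2Cl2, 0 °C; then DBU, 0 °C to rt, dark
Reagents that add atoms: methanesulfonyl chloride, CS(=O)(=O)Cl (its mesyl group is carried by 33 only)
Why: Mesylation and base-induced elimination through the acidic C12–H (E1cB-like) is the usual dehydration of pyranone aldols. It gives the conjugated alkene with pyranone and chain trans, whichever diastereomer of 32 enters.

Step 20
Reactants: 34 all-E triene pyranone, bis-acetonide
Product: 35 tetrol (C3, C4, C5, C6 hydroxyls free, all β)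
Conditions: 1 M aq HCl, THF, rt, dark
Reagents that add atoms: none
Why: Acid hydrolysis of isopropylidene ketals; the triene is conjugated with the electron-poor pyranone and is therefore a weak base. All C–O bonds of the ring stay intact, so no stereocentre is touched.

Step 21
Reactants: 35 tetrol
Product: 36 amaurone B
Conditions: Ac2O, pyridine, DMAP (cat.), CH2Cl2, 0 °C to rt, dark
Reagents that add atoms: acetic anhydride, CC(=O)OC(C)=O
Why: Acetylation distinguishes the secondary hydroxyls at C4 and C6 from the two tertiary, mutually hydrogen-bonded hydroxyls at C3 and C5, which react much more slowly under these conditions.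

## Compound list

1 | prop-2-yn-1-ol | C#CCO | starting material
2 | 4-methyl-2,5-dihydro-1,2-oxamagnesole (cyclic alkenylmagnesium alkoxide) | CC1=C[Mg]OC1 | intermediate
3 | (Z)-3-iodo-2-methylprop-2-en-1-ol | OC/C(C)=C\I | intermediate
4 | ethyl (triphenylphosphoranylidene)acetate | CCOC(=O)C=P(c1ccccc1)(c1ccccc1)c1ccccc1 | starting material
5 | (Z)-3-iodo-2-methylprop-2-enal | O=C/C(C)=C\I | intermediate
6 | ethyl (2E,4Z)-5-iodo-4-methylpenta-2,4-dienoate | CCOC(=O)/C=C/C(C)=C\I | intermediate
7 | (2E,4Z)-5-iodo-4-methylpenta-2,4-dien-1-ol | OC/C=C/C(C)=C\I | intermediate
8 | but-2-yne | CC#CC | starting material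
9 | 2-[(Z)-but-2-en-2-yl]-4,4,5,5-tetramethyl-1,3,2-dioxaborolane | C/C=C(\C)B1OC(C)(C)C(C)(C)O1 | intermediate
10 | (2E,4Z,6E)-4,6-dimethylocta-2,4,6-trien-1-ol | C/C=C(C)/C=C(C)\C=C\CO | intermediate
11 | rac-[(1S,6S)-3,5,6-trimethylcyclohexa-2,4-dien-1-yl]methanol (racemate, needed enantiomer drawn) | OC[C@@H]1[C@H](C)C(C)=CC(C)=C1 | intermediate
12 | [(1S,6S)-3,5,6-trimethylcyclohexa-2,4-dien-1-yl]methyl acetate | CC(=O)OC[C@@H]1[C@H](C)C(C)=CC(C)=C1 | intermediate
13 | (4,6,8-trimethyl-2,3-dioxabicyclo[2.2.2]oct-5-en-7-yl)methyl acetate, O–O bridge from C3 to C6 on the β face | CC(=O)OC[C@@H]1[C@H](C)[C@]2(C)C=C(C)[C@H]1OO2 | intermediate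
14 | (2,5-dihydroxy-3,5,6-trimethylcyclohex-3-en-1-yl)methyl acetate, C3-OH and C6-OH β | CC(=O)OC[C@@H]1[C@H](C)[C@@](C)(O)C=C(C)[C@H]1O | intermediate
15 | cyclic O4,O5 dioxoosmium ester of 16, chelated by TMEDA | CC(=O)OC[C@@H]1[C@H](C)[C@@](C)(O)[C@H]2O[Os-2]3(=O)(=O)([N+](C)(C)CC[N+]3(C)C)O[C@@]2(C)[C@H]1O | intermediate
16 | (2,3,4,5-tetrahydroxy-3,5,6-trimethylcyclohexyl)methyl acetate, all hydroxyls β | CC(=O)OC[C@@H]1[C@H](C)[C@@](C)(O)[C@@H](O)[C@@](C)(O)[C@H]1O | intermediate
17 | 3,4:5,6-bis-O-isopropylidene derivative of 16 | CC(=O)OC[C@@H]1[C@H](C)[C@@]2(C)OC(C)(C)O[C@H]2[C@@]3(C)OC(C)(C)O[C@@H]13 | intermediate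
18 | bis-acetonide primary alcohol | OC[C@@H]1[C@H](C)[C@@]2(C)OC(C)(C)O[C@H]2[C@@]3(C)OC(C)(C)O[C@@H]13 | intermediate
19 | bis-acetonide aldehyde | O=C[C@@H]1[C@H](C)[C@@]2(C)OC(C)(C)O[C@H]2[C@@]3(C)OC(C)(C)O[C@@H]13 | intermediate
20 | 2-(triphenylphosphoranylidene)propanal | CC(C=O)=P(c1ccccc1)(c1ccccc1)c1ccccc1 | starting material
21 | (E)-2-methylenal, bis-acetonide | O=C/C(C)=C/[C@@H]1[C@H](C)[C@@]2(C)OC(C)(C)O[C@H]2[C@@]3(C)OC(C)(C)O[C@@H]13 | intermediate
22 | (triphenylphosphoranylidene)acetaldehyde | O=CC=P(c1ccccc1)(c1ccccc1)c1ccccc1 | starting material
23 | (2E,4E)-4-methyldienal, bis-acetonide | O=C/C=C/C(C)=C/[C@@H]1[C@H](C)[C@@]2(C)OC(C)(C)O[C@H]2[C@@]3(C)OC(C)(C)O[C@@H]13 | intermediate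
24 | methyl 2-methyl-3-oxopentanoate | CCC(=O)C(C)C(=O)OC | starting material
25 | N-methoxy-N-methylpropanamide | CCC(=O)N(C)OC | starting material
26 | dilithium dianion of 24 | [Li+].[Li+].CC=C([O-])C(C)=C([O-])OC | intermediate
27 | methyl 2,4-dimethyl-3,5-dioxoheptanoate | CCC(=O)C(C)C(=O)C(C)C(=O)OC | intermediate
28 | 6-ethyl-4-hydroxy-3,5-dimethyl-2H-pyran-2-one | CCc1oc(=O)c(C)c(O)c1C | intermediate
29 | 6-ethyl-4-hydroxy-2-methoxy-3,5-dimethylpyrylium triflate | CCc1[o+]c(OC)c(C)c(O)c1C.[O-]S(=O)(=O)C(F)(F)F | intermediate
30 | 2-ethyl-6-methoxy-3,5-dimethyl-4H-pyran-4-one | CCc1oc(OC)c(C)c(=O)c1C | intermediate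
31 | lithium dienolate of 30 (2-ethylidene-2H-pyran-4-olate) | [Li+].CC=C1OC(OC)=C(C)C([O-])=C1C | intermediate
32 | aldol adduct, C11 and C12 unassigned, bis-acetonide | COc1oc(C(C)C(O)/C=C/C(C)=C/[C@@H]2[C@H](C)[C@@]3(C)OC(C)(C)O[C@H]3[C@@]4(C)OC(C)(C)O[C@@H]24)c(C)c(=O)c1C | intermediate
33 | C11 mesylate of 32 | COc1oc(C(C)C(OS(C)(=O)=O)/C=C/C(C)=C/[C@@H]2[C@H](C)[C@@]3(C)OC(C)(C)O[C@H]3[C@@]4(C)OC(C)(C)O[C@@H]24)c(C)c(=O)c1C | intermediate
34 | all-E triene pyranone, bis-acetonide | COc1oc(/C(C)=C/C=C/C(C)=C/[C@@H]2[C@H](C)[C@@]3(C)OC(C)(C)O[C@H]3[C@@]4(C)OC(C)(C)O[C@@H]24)c(C)c(=O)c1C | intermediate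
35 | bis(deacetyl)amaurone B (tetrol) | COc1oc(/C(C)=C/C=C/C(C)=C/[C@@H]2[C@H](C)[C@@](C)(O)[C@@H](O)[C@@](C)(O)[C@H]2O)c(C)c(=O)c1C | intermediate
36 | amaurone B | COc1oc(/C(C)=C/C=C/C(C)=C/[C@@H]2[C@H](C)[C@@](C)(O)[C@@H](OC(C)=O)[C@@](C)(O)[C@H]2OC(C)=O)c(C)c(=O)c1C | target

## Step count and least certain steps

Total: 21 steps. Longest linear sequence: 17 steps (1, 2, 3, 5–14, 18–21). Step 4 and steps 15–17 are side branches.

**Step 6 (key step).**
- Risk: the closure may be too slow at temperatures that substrate and product tolerate. Prolonged heating then brings hydrogen shifts in the diene and oxidative aromatisation by traces of air, and the volatile diene can be lost on isolation and during the slow enzymatic step that follows.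
- Fallback (sets out from 10, returns at 17): 10 would be acetylated (Ac2O, pyridine) to (2E,4Z,6E)-4,6-dimethylocta-2,4,6-trien-1-yl acetate F1, which has no protic group and is less volatile. F1 would be closed in toluene. The cooled solution, holding 12 as the racemate, would be photooxygenated and reduced under the conditions of step 8 without isolating the diene. Racemic 14, 16 and 17 would follow by steps 9 and 10. The enantiomers of the robust bis-acetonide would then be separated by preparative chromatography on a chiral stationary phase.

**Step 7.**
- Risk: enantiomer discrimination may be poor, because the stereocentre is one atom away from the reacting oxygen and its two ring branches differ little in size. The wanted enantiomer is the faster one, so its purity is capped by the selectivity of the enzyme.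
- Fallback (sets out from 11, returns at 12): covalent resolution. Compound 11 would be esterified with (1S)-camphanic chloride (Et3N, DMAP) and the diastereomers separated by crystallisation or chromatography to give [(1S,6S)-3,5,6-trimethylcyclohexa-2,4-dien-1-yl]methyl (1S,4R)-camphanate F2. Methanolysis (K2CO3, MeOH) would give the enantiopure (1S,6S)-alcohol F3, and Ac2O/pyridine would give 12.

**Step 9.**
- Risk: facial selectivity may be incomplete, or osmylation may be slow at a trisubstituted alkene next to a quaternary carbon. The acetate may migrate or be lost while the osmate is cleaved.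
- Fallback (sets out from 13, returns at 16): steric instead of hydrogen-bond control. Endoperoxide 13 would be isolated and dihydroxylated with catalytic OsO4 and N-methylmorpholine N-oxide in aqueous acetone. In unsubstituted bicyclic endoperoxides osmium attacks anti to the peroxide bridge. In 13 that side of C4=C5 is filled by the C1 and C2 substituents, so attack should come from the peroxide side and give the C4,C5-β-diol endoperoxide F4. Reduction of its O–O bond with thiourea would give 16.

**Step 14.**
- Risk: over-homologation is possible, because the unhindered product dienal is at least as electrophilic as the α-branched enal 21. Conversion may also be slow, with erosion of geometry.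
- Fallback (sets out from 21, returns at 23): Horner–Wadsworth–Emmons reaction of 21 with triethyl phosphonoacetate (LiCl, DBU, MeCN) would give ethyl dienoate F5, which cannot react further. Reduction with i-Bu2AlH would give dienol F6, and MnO2 oxidation would give 23.

**Step 20.**
- Risk: the pyranone methoxy group may be hydrolysed, the triene may isomerise under acid, or a tertiary carbinol carbon may ionise before the second, more hindered ketal has been released.
- Fallback (sets out from 23, returns at 35): the acid step is moved ahead of the pyranone. Dienal 23 would be hydrolysed (1 M aq HCl, THF) to tetrol dienal F7. The secondary hydroxyls would be silylated (Et3SiOTf, 2,6-lutidine, −78 °C) to give 4,6-bis(triethylsilyl) ether F8. Excess 31 would give aldol adduct F9. Mesylation to mesylate F10 and treatment with DBU would give bis(triethylsilyl) triene F11. HF·pyridine in THF would then release 35 under conditions that methoxypyranones tolerate.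

## Further compounds

F1 | step 6 | (2E,4Z,6E)-4,6-dimethylocta-2,4,6-trien-1-yl acetate | C/C=C(C)/C=C(C)\C=C\COC(C)=O
F2 | step 7 | [(1S,6S)-3,5,6-trimethylcyclohexa-2,4-dien-1-yl]methyl (1S,4R)-camphanate | C[C@@]12CC[C@@](C1(C)C)(OC2=O)C(=O)OC[C@@H]3[C@H](C)C(C)=CC(C)=C3
F3 | step 7 | [(1S,6S)-3,5,6-trimethylcyclohexa-2,4-dien-1-yl]methanol, single enantiomer | OC[C@@H]1[C@H](C)C(C)=CC(C)=C1
F4 | step 9 | C4,C5-β-diol of endoperoxide 13 | CC(=O)OC[C@@H]1[C@H](C)[C@]2(C)[C@@H](O)[C@@](C)(O)[C@H]1OO2
F5 | step 14 | ethyl (2E,4E)-4-methyl-5-(ring C1)penta-2,4-dienoate, bis-acetonide | CCOC(=O)/C=C/C(C)=C/[C@@H]1[C@H](C)[C@@]2(C)OC(C)(C)O[C@H]2[C@@]3(C)OC(C)(C)O[C@@H]13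
F6 | step 14 | (2E,4E)-4-methyl-5-(ring C1)penta-2,4-dien-1-ol, bis-acetonide | OC/C=C/C(C)=C/[C@@H]1[C@H](C)[C@@]2(C)OC(C)(C)O[C@H]2[C@@]3(C)OC(C)(C)O[C@@H]13
F7 | step 20 | tetrol dienal | O=C/C=C/C(C)=C/[C@@H]1[C@H](C)[C@@](C)(O)[C@@H](O)[C@@](C)(O)[C@H]1O
F8 | step 20 | 4,6-bis(triethylsilyl) ether of F7 | O=C/C=C/C(C)=C/[C@@H]1[C@H](C)[C@@](C)(O)[C@@H](O[Si](CC)(CC)CC)[C@@](C)(O)[C@H]1O[Si](CC)(CC)CC
F9 | step 20 | aldol adduct of F8 and 31, C11 and C12 unassigned | COc1oc(C(C)C(O)/C=C/C(C)=C/[C@@H]2[C@H](C)[C@@](C)(O)[C@@H](O[Si](CC)(CC)CC)[C@@](C)(O)[C@H]2O[Si](CC)(CC)CC)c(C)c(=O)c1C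
F10 | step 20 | C11 mesylate of F9 | COc1oc(C(C)C(OS(C)(=O)=O)/C=C/C(C)=C/[C@@H]2[C@H](C)[C@@](C)(O)[C@@H](O[Si](CC)(CC)CC)[C@@](C)(O)[C@H]2O[Si](CC)(CC)CC)c(C)c(=O)c1C
F11 | step 20 | all-E triene pyranone, 4,6-bis(triethylsilyl) ether | COc1oc(/C(C)=C/C=C/C(C)=C/[C@@H]2[C@H](C)[C@@](C)(O)[C@@H](O[Si](CC)(CC)CC)[C@@](C)(O)[C@H]2O[Si](CC)(CC)CC)c(C)c(=O)c1C
A1 | alternative 1 | cyclic α-ketol, C4 ketone, C3 tertiary alcohol, C5/C6 acetonide, O7 TBS ether | CC(C)(C)[Si](C)(C)OC[C@@H]1[C@H](C)[C@@](C)(O)C(=O)[C@@]2(C)OC(C)(C)O[C@@H]12
A2 | alternative 1 | acyclic keto aldehyde, C4 aldehyde and C3 methyl ketone | CC(C)(C)[Si](C)(C)OC[C@H]([C@H](C)C(C)=O)[C@@H]1OC(C)(C)O[C@]1(C)C=O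
A3 | alternative 2 | trans-2-hydroxycyclohexanecarbaldehyde with all six ring centres | O=C[C@@H]1[C@H](C)[C@@](C)(O[Si](CC)(CC)CC)[C@H]2OC(C)(C)O[C@@]2(C)[C@H]1O
A4 | alternative 2 | acyclic C6,C7 dialdehyde | O=CC[C@H](C)[C@@](C)(O[Si](CC)(CC)CC)[C@H]1OC(C)(C)O[C@@]1(C)C=O
A5 | alternative 3 | acetonide-bridged bicyclic ketol (2,4-dioxabicyclo[3.3.1]nonan-9-one) | CC(C)(C)[Si](C)(C)OC[C@@H]1[C@H](C)[C@@]2(C)OC(C)(C)O[C@](C)(C2=O)[C@H]1O
A6 | alternative 3 | meso cis-2,2,4,6-tetramethyl-1,3-dioxan-5-one | C[C@H]1OC(C)(C)O[C@@H](C)C1=O
A7 | alternative 3 | trimethylsilyl enol ether of A6 (remaining centre either way) | CC1OC(C)(C)OC(C)=C1O[Si](C)(C)C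
A8 | alternative 3 | (E)-2-[(tert-butyldimethylsilyloxy)methyl]but-2-enal | C/C=C(/C=O)CO[Si](C)(C)C(C)(C)C
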